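**Assumptions.** The SMILES corresponds to (S)-alkannin isovalerate, because the carbinol carbon is (S) by CIP analysis. The naphthazarin side-chain regioisomer is drawn as a single tautomer, since the 2- and 6-substituted forms interconvert by proton transfer.

## Retrosynthetic overview
- Target **1** is disconnected at the ester to (S)-alkannin **2** and isovaleryl chloride **3**.
- Alkannin **2** comes from enantioselective reduction of the aryl ketone **4**, which sets the only stereocentre.
- Ketone **4** comes from a radical C–H acylation, the key step, of naphthazarin **5** with 4-methylpent-3-enal **6**.
- Naphthazarin **5** comes from hydroquinone **7** and maleic anhydride **8** by double Friedel–Crafts acylation. This forms the quinone ring and is the only ring-forming step.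

## Forward route

**Step 1**
Reactants: **7** hydroquinone; **8** maleic anhydride
Product: **5** naphthazarin (5,8-dihydroxy-1,4-naphthoquinone)
Conditions: AlCl3/NaCl melt (about 5:1 w/w), 180 °C, 15 min; then ice/aq. HCl
Reagents that add atoms: none
Why: Double Friedel–Crafts acylation and cyclisation of hydroquinone with maleic anhydride (Zahn naphthazarin synthesis) builds the second ring. The dihydronaphthazarin intermediate is dehydrogenated in the melt, and no stereocentre is involved.

**Step 2**
Reactants: **5** naphthazarin (3 equiv, also the terminal oxidant); **6** 4-methylpent-3-enal (1 equiv)
Product: **4** 2-(4-methylpent-3-enoyl)-5,8-dihydroxy-1,4-naphthoquinone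
Conditions: tetrabutylammonium decatungstate (2 mol%), 390 nm LEDs, MeCN (0.3 M), Ar, 10 °C; then open to air (or Ag2O) to reoxidise the leuco species
Reagents that add atoms: none (the aldehyde is the reactant)
Why: Photo-excited decatungstate abstracts the aldehydic hydrogen by HAT. The nucleophilic acyl radical adds to the electron-poor C2=C3 bond of the quinone (Minisci/Giese-type radical conjugate addition), and oxidation rearomatises the ring to the acylquinone. Proposed new method: the closest known reaction is radical acylation of quinones with aldehydes. The β,γ-unsaturated acyl radical can lose CO to give the prenyl radical, so the reaction is run with excess, concentrated quinone (0.3 M) at low temperature so that addition outcompetes decarbonylation. Excess naphthazarin also avoids bis-acylation.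

**Step 3**
Reactant: **4** ketone
Product: **2** (S)-alkannin, (S)-5,8-dihydroxy-2-(1-hydroxy-4-methylpent-3-enyl)-1,4-naphthoquinone
Conditions: RuCl[(S,S)-TsDPEN](p-cymene) (2 mol%), HCO2H/Et3N (5:2), CH2Cl2, 25 °C; then air or MnO2 to restore the quinone
Reagents that add atoms: none (formate supplies only hydrogen)
Why: Noyori–Ikariya asymmetric transfer hydrogenation of an aryl alkyl ketone with the (S,S)-catalyst gives the (S)-carbinol. The CIP priorities here (OH > aryl > CH2 > H) match those of acetophenone, so the (S,S)-catalyst delivers the (S)-alcohol. Proposed new method: the quinone is first reduced by Ru–H/formate to the leuco-naphthazarin, which carries an electron-rich, peri-H-bonded aryl ketone, similar to an o-hydroxyaryl ketone. The ketone is reduced enantioselectively in that form and air reoxidation then regenerates the quinone without touching the stereocentre.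

**Step 4**
Reactants: **2** (S)-alkannin; **3** isovaleryl chloride
Product: **1** isovalerylalkannin
Conditions: **3** (1.2 equiv), pyridine (3 equiv), CH2Cl2, 0 °C, 1 h
Reagents that add atoms: isovaleryl chloride, CC(C)CC(=O)Cl
Why: Schotten–Baumann-type acylation occurs at the free secondary alcohol, because the two peri-phenols are chelated to the quinone carbonyls and are unreactive. No bond to the carbinol carbon is broken, and the mild base and low temperature avoid quinone-methide racemisation.

## Checks
- **Structure:** the naphthazarin core, the 2-substituent –CH(O2CCH2CHMe2)CH2CH=CMe2 and the (S) centre all match the target SMILES.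
- **Atom balance:** C10H6O4 (**5**) + C6H10O (**6**) − 2H gives C16H14O5 (**4**); +2H gives C16H16O5 (**2**); + C5H8O gives C21H24O6 (**1**).
- **Stereocentre:** it is set only in step 3 and is not touched in step 4.
- **Functional groups:** the trisubstituted alkene survives HAT acylation, formate/Ru–H and acylation. The phenols survive because they are chelated.

## Compound list
1 | isovalerylalkannin, (S)-1-(5,8-dihydroxy-1,4-dioxo-naphthalen-2-yl)-4-methylpent-3-enyl 3-methylbutanoate | CC(C)=CC[C@H](OC(=O)CC(C)C)C1=CC(=O)c2c(O)ccc(O)c2C1=O | target
2 | (S)-alkannin | CC(C)=CC[C@H](O)C1=CC(=O)c2c(O)ccc(O)c2C1=O | intermediate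
3 | isovaleryl chloride | CC(C)CC(Cl)=O | starting material
4 | 2-(4-methylpent-3-enoyl)-5,8-dihydroxy-1,4-naphthoquinone | CC(C)=CCC(=O)C1=CC(=O)c2c(O)ccc(O)c2C1=O | intermediate
5 | naphthazarin | O=C1C=CC(=O)c2c(O)ccc(O)c12 | intermediate
6 | 4-methylpent-3-enal | CC(C)=CCC=O | starting material
7 | hydroquinone | Oc1ccc(O)cc1 | starting material
8 | maleic anhydride | O=C1C=CC(=O)O1 | starting material

**Total steps:** 4. **Longest linear sequence:** 4 (7 + 8 → 5 → 4 → 2 → 1).

## Three steps most likely to fail
1. **Step 2 (radical acylation).** The acyl radical may decarbonylate to the prenyl radical, the β,γ-enone may isomerise into conjugation, or bis-acylation may occur.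
   - Fallback: a different approach is radical hydroxyalkylation of naphthazarin with 4-methylpent-3-en-1-ol (HAT, S2O8²⁻/Ag⁺) to give racemic alkannin. Then perform a lipase-catalysed kinetic resolution by acylation with vinyl isovalerate, which also delivers the ester directly.
2. **Step 3 (transfer hydrogenation).** The Ru–H/formate system may over-reduce the quinone or give low conversion or ee on the peri-hydroxylated ketone.
   - Fallback: use an NADPH-dependent ketoreductase with iPrOH cofactor recycling in buffer on ketone **4**, or a CBS reduction after bis-silylation of the phenols.
3. **Step 4 (esterification).** The benzylic carbinol next to the quinone can racemise through a quinone methide, and the phenols may be acylated.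
   - Fallback: enzymatic transesterification of **2** with vinyl isovalerate (lipase, neutral conditions, tert-butyl methyl ether), which gives chemoselective acylation of the side-chain alcohol without racemisation.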